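**Remark (assumption):** the target has no stereocentre and is drawn as the neutral bis-phenol. All numbered starting materials, including vinylboronic ester 12, are taken to be purchasable.

## Analysis of the target

The target 17 is an open-chain bis-bibenzyl: four benzene rings joined by two CH2–CH2 bridges and one diaryl ether oxygen, with no other ring and no stereocentre. Ring A is a 3-methoxyphenyl group. Ring B is a phenol that carries the A–B bridge at C1, the aryloxy group at C3 and the hydroxyl at C4. Ring C is para-disubstituted by the ether oxygen and the C–D bridge, and ring D is a 3-hydroxyphenyl group. Since nothing is stereogenic, only positional relationships have to be set: on ring B the hydroxyl para and the aryloxy group meta to the bridge, meta patterns on rings A and D, para on ring C. The sensitive groups are the two free phenols, of which the ring B phenol is an electron-rich catechol monoether. They must be freed without touching the ring A methyl ether, so a global demethylation is excluded and the phenols travel as benzyl ethers. The difficulty is that the two halves look alike (two meta-oxygenated phenethyl units), so the methyl ether end and the hydroxyl ends must be kept apart while two saturated two-carbon bridges are forged between arenes. The strategy rests on the A–B bridge: a bare ethylene whose two carbons each carry exactly one aryl group, C1 of ring A and C1 of ring B. That is the pattern a vinyl group acquires when one aryl group is delivered to each of its carbons.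

## Retrosynthetic reasoning

**17 to 16.** The two phenolic O–H bonds are traced back to O–benzyl bonds in the bis-benzyl ether 16, 1-(benzyloxy)-2-{4-[2-(3-benzyloxyphenyl)ethyl]phenoxy}-4-[2-(3-methoxyphenyl)ethyl]benzene. Benzyl is chosen because hydrogenolysis leaves the ring A methyl ether alone. It also survives carbonate bases, ylides, alkyllithium at low temperature and fluoride, which are all used earlier.

**16 to 15.** One benzylic C–H bond of the A–B bridge, on the carbon next to ring B, is replaced by a C–B bond, giving the pinacol boronate 15. The boron is the trace left by the bond-forming step. The forward reaction only has to exchange boron for hydrogen, and the single stereocentre of 15 disappears in doing so.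

**15 to 9, 12 and 11.** Both bonds flanking the ethylene are cut at once: C1 of ring B to CH, and CH2 to C1 of ring A. This leaves the ring B bromide 9 (used as its aryllithium 13), vinylboronic ester 12 as the two-carbon unit, and 3-methoxyphenyl triflate 11 as ring A. The cut is made at this bridge for three reasons:
- Ring A is the simplest ring and enters last with its methyl ether in place, so no intermediate ever carries a methyl and a benzyl ether that must be told apart.
- Ring B bears a para-alkoxy group, which makes it a good migrating group.
- The bridge is formed at the alkane oxidation level, so no alkene or alkyne has to be reduced afterwards.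

The forward reaction must pass through the boron ate complex 14 and a palladium-induced 1,2-shift.

**9 to 8.** The saturated C–D bridge is traced back to the stilbene 8. The forward reduction must spare the C–Br bond and both O–benzyl bonds, which calls for hydrogen transfer without a metal surface.

**8 to 4 and 6.** The C=C bond is cut to the aldehyde 4 and the ylide 7, which comes from the phosphonium salt 6 and in turn from the benzylic bromide 5. The aldehyde on ring C is needed anyway to activate the ether formation, so it serves twice.

**4 to 3.** The C–Br bond on ring B is removed, leaving aldehyde 3. The forward bromination must go para to the benzyloxy group. The order matters: phenol 1 itself would brominate para to its free hydroxyl, the wrong carbon. Once that oxygen is arylated by an electron-poor ring, the benzyloxy group becomes the dominant director.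

**3 to 1 and 2.** The ether bond between oxygen and C4 of ring C is cut, giving 2-(benzyloxy)phenol 1 and 4-fluorobenzaldehyde 2. The forward reaction is a nucleophilic aromatic substitution activated by the para-formyl group.

**11 to 10.** The S–O bond is cut, giving 3-methoxyphenol 10. The forward step is a routine triflation.

## Alternatives that were turned down

**Alternative 1:** Ring C is built by a [4+2] cycloaddition.
- Disconnection: two C–C bonds of ring C, leading to the 2-aryloxybuta-1,3-diene A1 (which already carries rings A and B and their bridge on oxygen) and the ethynyl ketone A2 (which carries ring D).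
- Forward key step: thermal Diels–Alder reaction of A1 with A2 gives the 1,4-cyclohexadiene A3. An oxidation then has to aromatise the ring, the carbonyl has to be reduced to a methylene group, and the benzyl ethers are cleaved.
- For it: the ether oxygen sits on an sp2 carbon before ring C exists, so no activating group on ring C and no aryl–oxygen coupling is needed. The donor diene and acceptor alkyne are matched for the 1,4 pattern. Ring B needs no regioselective bromination and no organolithium. On these points it is as strong as or stronger than the chosen route.
- Against it: A1 is only weakly activated (aryloxy, not silyloxy or amino), is awkward to make and is prone to polymerise. A2 has doubly activated methylene protons and can isomerise to an allenyl ketone. Two redox corrections follow the cycloaddition. The A–B bridge still has to be made beforehand by some other method. A benzene ring that can be bought as 2 is constructed from scratch.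
- Comparison: the chosen strategy buys all four rings and spends its one demanding step on two C–C bonds formed directly at the final oxidation level.

**Alternative 2:** Ring B is built by annulation.
- Disconnection: two C–C bonds of ring B, leading to the aldehyde A4 and the aryloxymethyl vinyl ketone A5.
- Forward key step: a secondary-amine enamine of A4 adds to A5 in a conjugate addition, and the keto aldehyde closes by aldol condensation to the cyclohexenone A6. A6 must then be dehydrogenated to the phenol and debenzylated.
- For it: the ring B hydroxyl arises from the carbonyl, unprotected and in the right place relative to the aryloxy group, so ring B poses no regiochemical question. The diaryl ether comes from a plain O-alkylation at an sp3 carbon. Here it is stronger than the chosen route, which relies on a directing-group argument in step 2.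
- Against it: A5 is a polymerisable, base-sensitive enone. It has to be made from a ring C phenol that already carries the C–D bridge and a protected ring D, which is a synthesis in itself. A6 is two hydrogens short of aromatic, and oxidants that aromatise cyclohexenones also attack the four benzylic positions and the benzyl ether.
- Comparison: the chosen route offers a shorter sequence in which ring B is never at a wrong oxidation level.

**Alternative 3:** Ring D is built by a polyketide-style [3+3] condensation.
- Disconnection: two C–C bonds of ring D, leading to the bis-silyl dienol ether of methyl acetoacetate A7 and the β-keto acetal A8, which carries the rest of the molecule.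
- Forward key step: a strong Lewis acid promotes condensation of A7 with A8 and aromatisation to the salicylate A9. The ester must then be hydrolysed, the acid decarboxylated, and the benzyl ether cleaved.
- For it: the meta relationship of hydroxyl and bridge on ring D is guaranteed, the phenol arrives free, and the C–D bridge is saturated from the start. On that last point it is stronger than the Wittig and reduction pair used here.
- Against it: A8 needs a long chain extension from ring C. A carboxyl carbon is brought in only to be removed under forcing thermal conditions. A strong Lewis acid meets three aryl ethers. Ring D is the cheapest ring to buy, as bromide 5.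
- Comparison: the chosen route takes ring D from the shelf and keeps its risk in one catalytic step rather than in a long preparation of A8.

Key step: step 7

## Route

**Step 1**
Reactants: 1 2-(benzyloxy)phenol; 2 4-fluorobenzaldehyde
Product: 3 4-[2-(benzyloxy)phenoxy]benzaldehyde
Conditions: K2CO3, DMF, 120 °C
Reagents that add atoms: none
Why: Nucleophilic aromatic substitution (addition–elimination): the phenoxide of 1 attacks C4 of 2, the para-formyl group stabilises the anionic intermediate, and fluoride leaves. The benzyl ether and the aldehyde are inert to carbonate in DMF.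

**Step 2**
Reactants: 3 4-[2-(benzyloxy)phenoxy]benzaldehyde
Product: 4 4-[2-(benzyloxy)-5-bromophenoxy]benzaldehyde
Conditions: NBS, MeCN, 0 °C to rt, dark
Reagents that add atoms: N-bromosuccinimide, O=C1CCC(=O)N1Br
Why: Electrophilic aromatic bromination: on ring B the benzyloxy oxygen is the stronger donor because the lone pairs of the diaryl ether oxygen are shared with the formyl-bearing ring C, so substitution should go para to the benzyloxy group, and ring C is deactivated by the aldehyde. Bromination is placed after the arylation because free phenol 1 would react para to its hydroxyl group.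

**Step 3**
Reactants: 5 3-(benzyloxy)benzyl bromide
Product: 6 [3-(benzyloxy)benzyl]triphenylphosphonium bromide
Conditions: PPh3, toluene, reflux
Reagents that add atoms: triphenylphosphine, c1ccc(P(c2ccccc2)c2ccccc2)cc1
Why: SN2 quaternisation of the phosphine by a benzylic bromide; the salt should precipitate from toluene and be collected by filtration.

**Step 4**
Reactants: 6 [3-(benzyloxy)benzyl]triphenylphosphonium bromide; 4 4-[2-(benzyloxy)-5-bromophenoxy]benzaldehyde
Product: 8 1-(benzyloxy)-4-bromo-2-{4-[2-(3-benzyloxyphenyl)ethenyl]phenoxy}benzene (E/Z mixture), via [3-(benzyloxy)benzylidene]triphenylphosphorane 7 (not isolated)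
Conditions: KOt-Bu, THF, 0 °C; then 4, 0 °C to rt
Reagents that add atoms: none
Why: Wittig olefination: deprotonation gives the semi-stabilised benzylide 7, which adds to the non-enolisable aldehyde 4 and collapses through the oxaphosphetane. The E/Z ratio does not matter because the double bond is reduced next, and the aryl bromide does not react with the ylide.

**Step 5**
Reactants: 8 1-(benzyloxy)-4-bromo-2-{4-[2-(3-benzyloxyphenyl)ethenyl]phenoxy}benzene (E/Z mixture)
Product: 9 1-(benzyloxy)-4-bromo-2-{4-[2-(3-benzyloxyphenyl)ethyl]phenoxy}benzene
Conditions: TsNHNH2 (excess, in portions), NaOAc, DME/H2O, reflux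
Reagents that add atoms: none
Why: Diimide reduction: the sulfonyl hydrazide loses sulfinate on heating and gives HN=NH, which transfers two hydrogens to the C=C bond in a concerted syn step. Unlike H2 on a metal surface it cannot cleave the C–Br bond or the benzyl ethers.

**Step 6**
Reactants: 10 3-methoxyphenol
Product: 11 3-methoxyphenyl trifluoromethanesulfonate
Conditions: Tf2O, pyridine, CH2Cl2, 0 °C
Reagents that add atoms: trifluoromethanesulfonic anhydride, O=S(=O)(OS(=O)(=O)C(F)(F)F)C(F)(F)F
Why: O-Sulfonylation of a phenol; it gives an electrophile whose leaving group stays off palladium as a non-coordinating counter-ion.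

**Step 7**
Reactants: 9 1-(benzyloxy)-4-bromo-2-{4-[2-(3-benzyloxyphenyl)ethyl]phenoxy}benzene; 12 4,4,5,5-tetramethyl-2-vinyl-1,3,2-dioxaborolane (vinylboronic acid pinacol ester); 11 3-methoxyphenyl trifluoromethanesulfonate
Product: 15 2-[1-{4-(benzyloxy)-3-[4-(2-(3-benzyloxyphenyl)ethyl)phenoxy]phenyl}-2-(3-methoxyphenyl)ethyl]-4,4,5,5-tetramethyl-1,3,2-dioxaborolane (configuration at the boron-bearing carbon not controlled), via aryllithium 13 (not isolated), via lithium aryl(vinyl)pinacolatoborate 14 (not isolated)
Conditions: t-BuLi (2 equiv), Et2O, −78 °C; 12, −78 °C to rt; solvent exchange to THF; Pd(OAc)2 (2 mol %), 1,1'-bis[bis(4-methoxy-3,5-dimethylphenyl)phosphino]-2,2'-bis[α-(dimethylamino)benzyl]ferrocene (2.4 mol %, either enantiomer), NaOTf, 11, 60 °C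
Reagents that add atoms: none
Why: Bromine–lithium exchange with two equivalents of t-BuLi at −78 °C is faster than any attack on the benzyl ethers and gives aryllithium 13, which adds to the vacant orbital on boron of 12 to form the four-coordinate boronate 14. Zerovalent palladium, formed from Pd(OAc)2 and the bisphosphine, inserts into the C–O bond of triflate 11 and gives a cationic divalent arylpalladium species that binds the vinyl group of 14. This activation triggers a 1,2-shift of the ring B aryl group from boron to the adjacent carbon, anti to palladium, while palladium bonds to the terminal carbon; reductive elimination then joins that CH2 to C1 of ring A and returns zerovalent palladium. The closest known reaction type is the palladium-catalysed conjunctive cross-coupling of vinylboron ate complexes with aryl triflates, in which aryl groups are established migrating groups. No ring is closed. One stereocentre is created at the boron-bearing benzylic carbon; its sense would follow the ligand enantiomer, but it is left uncontrolled because step 8 replaces boron by hydrogen. The selectivity needed is the metallate shift over direct transfer of the aryl or vinyl group from boron to palladium (Suzuki–Miyaura coupling) and over β-hydride elimination. It is secured by the cationic palladium centre (triflate electrophile, with the LiBr from the exchange removed as NaBr by NaOTf), by the wide-bite-angle ferrocenyl bisphosphine, which speeds reductive elimination, and by the electron-rich para-benzyloxyaryl migrating group.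

**Step 8**
Reactants: 15 2-[1-{4-(benzyloxy)-3-[4-(2-(3-benzyloxyphenyl)ethyl)phenoxy]phenyl}-2-(3-methoxyphenyl)ethyl]-4,4,5,5-tetramethyl-1,3,2-dioxaborolane
Product: 16 1-(benzyloxy)-2-{4-[2-(3-benzyloxyphenyl)ethyl]phenoxy}-4-[2-(3-methoxyphenyl)ethyl]benzene
Conditions: Bu4NF·3H2O, toluene, 80 °C
Reagents that add atoms: none
Why: Fluoride-mediated protodeboronation of a benzylic boronic ester: fluoride adds to boron and the resulting boronate hands its benzylic carbon to a proton of the hydrate water. The stereocentre disappears, and the ethers are inert to fluoride.

**Step 9**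
Reactants: 16 1-(benzyloxy)-2-{4-[2-(3-benzyloxyphenyl)ethyl]phenoxy}-4-[2-(3-methoxyphenyl)ethyl]benzene
Product: 17 2-{4-[2-(3-hydroxyphenyl)ethyl]phenoxy}-4-[2-(3-methoxyphenyl)ethyl]phenol
Conditions: H2 (1 atm), Pd/C, EtOAc/MeOH, rt
Reagents that add atoms: none
Why: Hydrogenolysis of two aryl benzyl ethers over Pd/C; the aryl methyl ether, the diaryl ether and the saturated bridges do not react, so both phenols are freed while ring A keeps its methoxy group.

## Compound list

1 | 2-(benzyloxy)phenol | Oc1ccccc1OCc1ccccc1 | starting material
2 | 4-fluorobenzaldehyde | O=Cc1ccc(F)cc1 | starting material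
3 | 4-[2-(benzyloxy)phenoxy]benzaldehyde | O=Cc1ccc(Oc2ccccc2OCc2ccccc2)cc1 | intermediate
4 | 4-[2-(benzyloxy)-5-bromophenoxy]benzaldehyde | O=Cc1ccc(Oc2cc(Br)ccc2OCc2ccccc2)cc1 | intermediate
5 | 3-(benzyloxy)benzyl bromide | BrCc1cccc(OCc2ccccc2)c1 | starting material
6 | [3-(benzyloxy)benzyl]triphenylphosphonium bromide | [Br-].c1ccc(COc2cccc(C[P+](c3ccccc3)(c3ccccc3)c3ccccc3)c2)cc1 | intermediate
7 | [3-(benzyloxy)benzylidene]triphenylphosphorane (formed in the flask, not isolated) | c1ccc(COc2cccc(C=P(c3ccccc3)(c3ccccc3)c3ccccc3)c2)cc1 | intermediate
8 | 1-(benzyloxy)-4-bromo-2-{4-[2-(3-benzyloxyphenyl)ethenyl]phenoxy}benzene (E/Z mixture, geometry not defined) | Brc1ccc(OCc2ccccc2)c(Oc2ccc(C=Cc3cccc(OCc4ccccc4)c3)cc2)c1 | intermediate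
9 | 1-(benzyloxy)-4-bromo-2-{4-[2-(3-benzyloxyphenyl)ethyl]phenoxy}benzene | Brc1ccc(OCc2ccccc2)c(Oc2ccc(CCc3cccc(OCc4ccccc4)c3)cc2)c1 | intermediate
10 | 3-methoxyphenol | COc1cccc(O)c1 | starting material
11 | 3-methoxyphenyl trifluoromethanesulfonate | COc1cccc(OS(=O)(=O)C(F)(F)F)c1 | intermediate
12 | 4,4,5,5-tetramethyl-2-vinyl-1,3,2-dioxaborolane | C=CB1OC(C)(C)C(C)(C)O1 | starting material
13 | {4-(benzyloxy)-3-[4-(2-(3-benzyloxyphenyl)ethyl)phenoxy]phenyl}lithium (formed in the flask, not isolated) | [Li]c1ccc(OCc2ccccc2)c(Oc2ccc(CCc3cccc(OCc4ccccc4)c3)cc2)c1 | intermediate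
14 | lithium {4-(benzyloxy)-3-[4-(2-(3-benzyloxyphenyl)ethyl)phenoxy]phenyl}(vinyl)(pinacolato)borate (formed in the flask, not isolated) | [Li+].C=C[B-]1(OC(C)(C)C(C)(C)O1)c1ccc(OCc2ccccc2)c(Oc2ccc(CCc3cccc(OCc4ccccc4)c3)cc2)c1 | intermediate
15 | 2-[1-{4-(benzyloxy)-3-[4-(2-(3-benzyloxyphenyl)ethyl)phenoxy]phenyl}-2-(3-methoxyphenyl)ethyl]-4,4,5,5-tetramethyl-1,3,2-dioxaborolane (configuration at the boron-bearing carbon undefined) | COc1cccc(CC(B2OC(C)(C)C(C)(C)O2)c2ccc(OCc3ccccc3)c(Oc3ccc(CCc4cccc(OCc5ccccc5)c4)cc3)c2)c1 | intermediate
16 | 1-(benzyloxy)-2-{4-[2-(3-benzyloxyphenyl)ethyl]phenoxy}-4-[2-(3-methoxyphenyl)ethyl]benzene | COc1cccc(CCc2ccc(OCc3ccccc3)c(Oc3ccc(CCc4cccc(OCc5ccccc5)c4)cc3)c2)c1 | intermediate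
17 | 2-{4-[2-(3-hydroxyphenyl)ethyl]phenoxy}-4-[2-(3-methoxyphenyl)ethyl]phenol | COc1cccc(CCc2ccc(O)c(Oc3ccc(CCc4cccc(O)c4)cc3)c2)c1 | target

## Step count and uncertain steps

Total: 9 steps. Longest linear sequence: 7 steps (steps 1, 2, 4, 5, 7, 8, 9); steps 3 and 6 are one-step branches.

**Step 7 (key step).**
- What may go wrong: bromide left on palladium blocks binding of the vinyl group, and the aryl group is then transferred directly from boron to palladium to give a biaryl. Incomplete halogen–lithium exchange leaves aryl bromide that competes with triflate 11 as the electrophile. The aryllithium may be protonated before it reaches boron. β-Hydride elimination may occur after the shift.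
- Fallback: it sets out from 9 and comes back to the route at 17. Sonogashira coupling of 9 with purchased 1-ethynyl-3-methoxybenzene F1 (PdCl2(PPh3)2, CuI, i-Pr2NH, DMF, 80 °C) should give the diarylalkyne 1-(benzyloxy)-2-{4-[2-(3-benzyloxyphenyl)ethyl]phenoxy}-4-[(3-methoxyphenyl)ethynyl]benzene F2. Hydrogenation of F2 (H2, Pd/C, EtOAc/MeOH) should saturate the triple bond and cleave both benzyl ethers in the same operation, giving 17 directly. This fallback is no longer than the main route, so the risk of the key step is affordable.

**Step 2.**
- What may go wrong: loss of positional selectivity, with bromination para to the aryloxy oxygen, on ring C ortho to the ether oxygen, or twice, because the two oxygen donors on ring B differ only moderately.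
- Fallback: it keeps 2 as the electrophile and comes back at 4, with the bromine position bought rather than made. Purchased 5-bromo-2-hydroxybenzaldehyde F3 is benzylated (benzyl bromide, K2CO3, DMF) to 2-(benzyloxy)-5-bromobenzaldehyde F4. Baeyer–Villiger oxidation (mCPBA, CH2Cl2) gives 2-(benzyloxy)-5-bromophenyl formate F5, and methanolysis (K2CO3, MeOH) gives 2-(benzyloxy)-5-bromophenol F6. Substitution of 2 by F6 (K2CO3, DMF, 120 °C) then gives 4.

**Step 5.**
- What may go wrong: incomplete reduction, because diimide disproportionates faster than it reduces a 1,2-diaryl alkene, leaving alkene that is hard to separate from 9.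
- Fallback: it sets out from 5 and 4, comes back at 9 and avoids any alkene. Bromide 5 is converted (Mg, Et2O, 0 °C, slow addition) into 3-(benzyloxy)benzylmagnesium bromide F7, which adds to aldehyde 4 at −78 °C to give 1-{4-[2-(benzyloxy)-5-bromophenoxy]phenyl}-2-[3-(benzyloxy)phenyl]ethanol F8. Ionic deoxygenation (Et3SiH, CF3CO2H, CH2Cl2, 0 °C) proceeds through the para-aryloxy-stabilised benzylic cation and gives 9.

**Step 8.**
- What may go wrong: slow C–B protonolysis, because the para-benzyloxy group of ring B disfavours build-up of negative charge on the benzylic carbon, with competing oxidation of the C–B bond by adventitious air.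
- Fallback: it sets out from 15 and comes back at 16. Oxidation (H2O2, NaOH, THF/H2O, 0 °C) gives 1-{4-(benzyloxy)-3-[4-(2-(3-benzyloxyphenyl)ethyl)phenoxy]phenyl}-2-(3-methoxyphenyl)ethanol F9. Ionic deoxygenation (Et3SiH, CF3CO2H, CH2Cl2, 0 °C) then gives 16, since the donor that slows carbanion formation now stabilises the benzylic cation.

## Further compounds

F1 | step 7 | 1-ethynyl-3-methoxybenzene (purchased) | COc1cccc(C#C)c1
F2 | step 7 | 1-(benzyloxy)-2-{4-[2-(3-benzyloxyphenyl)ethyl]phenoxy}-4-[(3-methoxyphenyl)ethynyl]benzene | COc1cccc(C#Cc2ccc(OCc3ccccc3)c(Oc3ccc(CCc4cccc(OCc5ccccc5)c4)cc3)c2)c1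
F3 | step 2 | 5-bromo-2-hydroxybenzaldehyde (purchased) | O=Cc1cc(Br)ccc1O
F4 | step 2 | 2-(benzyloxy)-5-bromobenzaldehyde | O=Cc1cc(Br)ccc1OCc1ccccc1
F5 | step 2 | 2-(benzyloxy)-5-bromophenyl formate | O=COc1cc(Br)ccc1OCc1ccccc1
F6 | step 2 | 2-(benzyloxy)-5-bromophenol | Oc1cc(Br)ccc1OCc1ccccc1
F7 | step 5 | 3-(benzyloxy)benzylmagnesium bromide | Br[Mg]Cc1cccc(OCc2ccccc2)c1
F8 | step 5 | 1-{4-[2-(benzyloxy)-5-bromophenoxy]phenyl}-2-[3-(benzyloxy)phenyl]ethanol (racemic) | OC(Cc1cccc(OCc2ccccc2)c1)c1ccc(Oc2cc(Br)ccc2OCc2ccccc2)cc1
F9 | step 8 | 1-{4-(benzyloxy)-3-[4-(2-(3-benzyloxyphenyl)ethyl)phenoxy]phenyl}-2-(3-methoxyphenyl)ethanol (configuration undefined) | COc1cccc(CC(O)c2ccc(OCc3ccccc3)c(Oc3ccc(CCc4cccc(OCc5ccccc5)c4)cc3)c2)c1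
A1 | alternative 1 | 1-(benzyloxy)-2-(buta-1,3-dien-2-yloxy)-4-[2-(3-methoxyphenyl)ethyl]benzene | C=CC(=C)Oc1cc(CCc2cccc(OC)c2)ccc1OCc1ccccc1
A2 | alternative 1 | 1-[3-(benzyloxy)phenyl]but-3-yn-2-one | C#CC(=O)Cc1cccc(OCc2ccccc2)c1
A3 | alternative 1 | 1-(4-{2-(benzyloxy)-5-[2-(3-methoxyphenyl)ethyl]phenoxy}cyclohexa-1,4-dien-1-yl)-2-[3-(benzyloxy)phenyl]ethanone | O=C(Cc1cccc(OCc2ccccc2)c1)C1=CCC(Oc2cc(CCc3cccc(OC)c3)ccc2OCc2ccccc2)=CC1
A4 | alternative 2 | 4-(3-methoxyphenyl)butanal | COc1cccc(CCCC=O)c1
A5 | alternative 2 | 1-{4-[2-(3-benzyloxyphenyl)ethyl]phenoxy}but-3-en-2-one | C=CC(=O)COc1ccc(CCc2cccc(OCc3ccccc3)c2)cc1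
A6 | alternative 2 | 2-{4-[2-(3-benzyloxyphenyl)ethyl]phenoxy}-4-[2-(3-methoxyphenyl)ethyl]cyclohex-2-en-1-one (racemic) | O=C1CCC(CCc2cccc(OC)c2)C=C1Oc1ccc(CCc2cccc(OCc3ccccc3)c2)cc1
A7 | alternative 3 | 1-methoxy-1,3-bis(trimethylsilyloxy)buta-1,3-diene | COC(O[Si](C)(C)C)=CC(=C)O[Si](C)(C)C
A8 | alternative 3 | 5-(4-{2-(benzyloxy)-5-[2-(3-methoxyphenyl)ethyl]phenoxy}phenyl)-1,1-dimethoxypentan-3-one | COC(OC)CC(=O)CCc1ccc(Oc2cc(CCc3cccc(OC)c3)ccc2OCc2ccccc2)cc1
A9 | alternative 3 | methyl 2-[2-(4-{2-(benzyloxy)-5-[2-(3-methoxyphenyl)ethyl]phenoxy}phenyl)ethyl]-6-hydroxybenzoate | COC(=O)c1c(O)cccc1CCc1ccc(Oc2cc(CCc3cccc(OC)c3)ccc2OCc2ccccc2)cc1
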